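**Count Z.** Count the Z first, since this reckoning asks what the end state must be before asking how fast it comes. Dusk, dawn and spring share one charge and differ in temperature.

common to all: J 0.40 M; D 0.400 M; Z 0.520 M; X 8.00 mM; time 12 d
- dusk: at 70 °C until 6.0 d, from then on at 90 °C
- dawn: temperature 70 °C
- spring: temperature 90 °C

    J + Z → J.Z (k1 = 7.0 × 10⁻⁴ M⁻¹ min⁻¹, Ea1 = 87.0 kJ mol⁻¹)
    Z + D → Z.D (k2 = 6.7 × 10⁻⁴ M⁻¹ min⁻¹, Ea2 = 102 kJ mol⁻¹)
    J.Z + Z.D → E (k3 = 0.0034 M⁻¹ min⁻¹, Ea3 = 92.0 kJ mol⁻¹)
    J.Z + X → J.Z.X (k4 = 0.012 M⁻¹ min⁻¹, Ea4 = 70.0 kJ mol⁻¹)
    (constants at 70 °C)

- the list of constants is for 70 °C, to be carried to other temperatures by the activation energies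

* the flask that comes out highest in share of E in all that became E or J.Z.X, or "all alike" when all lie within 1.5 percentage points (dusk / dawn / spring / all alike)
* share of E in all that became E or J.Z.X, dusk
* share of E in all that became E or J.Z.X, dawn
* share of E in all that became E or J.Z.X, spring

**Turn Z.** Each E carries two Z, one through J.Z and one through Z.D, and each J.Z.X carries one. Z is then the limiting reagent, for 0.520 M is less than the 0.800 M that 0.40 M of J needs. Let X take its whole charge, and the remaining Z pays for 0.256 M of E, which is less than the 0.400 M of D. Within this count, and while Z stays short, more Z raises this E.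

**Turn X.** Now divide: 97.0 %. Call this S, the ceiling share: the E that Z can pay for once X has taken its full charge, over that E plus the X. More X lowers S in two ways, by adding J.Z.X and by taking Z from E.

**Turn time.** Ask next whether X really gets its charge. Reckoned at its starting rate, step 1 makes as much J.Z as there is X within 54.9 min, far shorter than 12 d. At 70 °C, step 4 also has a larger constant than step 3. At 70 °C and the charged Z, J has a half-life of 1.32 d by step 1, shorter than 12 d, so expect the end to be close.

**Turn temperature.** S contains no rate constant, so heat leaves it unmoved, although step 2 speeds up by 7.2 and step 4 by 3.9 between the coldest and hottest flask. I commit to 97.0 % for dusk, 97.0 % for dawn and 97.0 % for spring, a tie.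

**The forecast.** The forecast gives 96.9 % for dusk, 96.6 % for dawn and 96.7 % for spring, and answers all alike: "Temperature only changes the small leftover J.Z and the J.Z/Z.D balance". My S stands close to its highest value.

**The result.** The simulation gives 96.9 % for dusk, 96.6 % for dawn and 96.7 % for spring, hence all alike, and the forecast held. Each share lies close to S, 97.0 %.

**One reason.** The depletion of X, with 0 % of its charge left at the end of dawn and 0.24 % at the end of spring, is part of why the shares of these two flasks sit near S. In a run of dawn with X held at its charge, the share falls to 75.3 %. In the same run of spring it falls to 84.7 %.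

**Second flask.** Take dawn with 0.020 M of X. S becomes 92.6 %, and the simulation gives 91.6 %.

Its constants were chosen freely.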